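**Strategy.** The pyran ring is disconnected at C2–C3 and at O1–C8a. Both bonds are forged in one pot by a Claisen condensation/intramolecular SNAr chromone annulation: the enolate of a 2-fluoro-5-(MOM-oxy)acetophenone (future C3, C4 and benzo ring) is acylated by the ester of the complete side chain, whose carbonyl carbon and oxygen become C2 and O1, and the diketonate oxygen then displaces fluoride at C8a. The step exploits a temporary carbonyl at C4 of the pyran ring: it acidifies C3, activates the ortho C8a–F bond, and afterwards makes C2 a β-acceptor for asymmetric methyl conjugate addition, which sets (S)-C2, before reduction and dehydration convert it into the C3=C4 alkene.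

Key step: step 5

Remark on the chemistry: the sense of induction in step 6 is taken to be ligand-controlled; the ligand antipode that delivers methyl to the Re face of C2 of 11 (which corresponds to S) is assumed to be chosen. Compounds 1, 6 and 8 are assumed to be purchasable.

Step 1
Reactants: 1 dihydro-β-ionone, 4-(2,6,6-trimethylcyclohex-1-en-1-yl)butan-2-one
Product: 3 2-(but-3-yn-1-yl)-1,3,3-trimethylcyclohex-1-ene, via enol diethyl phosphate 2 (not isolated)
Conditions: LDA (1.05 equiv), THF, −78 °C; ClP(O)(OEt)2, −78 °C → rt; then LDA (2.3 equiv), −78 °C → rt; H2O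
Reagents that add atoms: none
Why: Kinetic deprotonation at the methyl group, O-phosphorylation and LDA-induced elimination of diethyl phosphate from the terminal enol phosphate should convert the methyl ketone into the terminal alkyne, the final deprotonation to the acetylide driving the sequence (ketone-to-alkyne conversion via an enol phosphate).

Step 2
Reactants: 3 2-(but-3-yn-1-yl)-1,3,3-trimethylcyclohex-1-ene
Product: 5 2-[(E)-4-iodo-3-methylbut-3-en-1-yl]-1,3,3-trimethylcyclohex-1-ene, via (E)-alkenyldimethylalane 4 (not isolated)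
Conditions: Me3Al (2 equiv), Cp2ZrCl2 (0.25 equiv), CH2Cl2, 0 °C → rt; then I2, THF, −30 → 0 °C
Reagents that add atoms: trimethylaluminium C[Al](C)C; iodine II
Why: Zirconium-catalysed carboalumination (Negishi) adds methyl and aluminium syn across the terminal alkyne with methyl on the internal carbon, and iodinolysis of the C–Al bond with retention should give the (E)-trisubstituted iodoalkene that fixes the side-chain alkene geometry.

Step 3
Reactants: 5 2-[(E)-4-iodo-3-methylbut-3-en-1-yl]-1,3,3-trimethylcyclohex-1-ene; 6 (3-ethoxy-3-oxopropyl)zinc bromide (0.5 M in THF)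
Product: 7 ethyl (E)-5-methyl-7-(2,6,6-trimethylcyclohex-1-en-1-yl)hept-4-enoate
Conditions: Pd(dppf)Cl2 (5 mol %), THF/DMA, 50 °C
Reagents that add atoms: none
Why: Negishi sp2–sp3 cross-coupling of the alkenyl iodide with the ester-tolerant zinc homoenolate should proceed with retention of alkene geometry and adds the three carbons that become the two side-chain CH2 groups next to the ring and C2 itself.

Step 4
Reactants: 8 1-(2-fluoro-5-hydroxyphenyl)ethan-1-one
Product: 9 1-[2-fluoro-5-(methoxymethoxy)phenyl]ethan-1-one
Conditions: MOMCl (1.3 equiv), i-Pr2NEt, CH2Cl2, 0 °C → rt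
Reagents that add atoms: chloromethyl methyl ether COCCl
Why: O-Alkylation of the phenol gives a MOM acetal that is inert to the bases, organometallics and hydride used later and prevents formation of a para-phenoxide, which would shut down the SNAr in step 5.

Step 5
Reactants: 9 1-[2-fluoro-5-(methoxymethoxy)phenyl]ethan-1-one (1.5 equiv); 7 ethyl (E)-5-methyl-7-(2,6,6-trimethylcyclohex-1-en-1-yl)hept-4-enoate
Product: 11 6-(methoxymethoxy)-2-[(E)-4-methyl-6-(2,6,6-trimethylcyclohex-1-en-1-yl)hex-3-en-1-yl]-4H-chromen-4-one, via 1,3-diketone 10 (not isolated)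
Conditions: NaH (3 equiv), THF, 0 → 65 °C; then DMF, 110 °C
Reagents that add atoms: none
Why: NaH converts 9 into its methyl-ketone enolate, whose carbon (future C3) attacks the ester carbonyl of 7 (future C2) in a crossed Claisen condensation driven by formation of the 1,3-diketonate 10; on heating in DMF the enolate oxygen on the C2 side adds to C8a ipso to fluorine, the Meisenheimer complex being stabilised by the ortho C4 carbonyl, and fluoride is expelled (intramolecular SNAr). The closest known reaction type is the chromone annulation of o-halogenoaryl 1,3-diketones (Claisen or Baker–Venkataraman-type diketone formation followed by O-arylation). The 4-pyranone ring closes by addition–elimination at an sp2 carbon, a favoured six-membered closure in which O1 bonds to C8a and the charge is relayed through C4a to the C4 carbonyl (6-endo-trig in Baldwin terms). No stereocentre is formed; C2 is deliberately left trigonal so that step 6 can set it. The step needs C- over O-acylation, secured by the thermodynamic preference for the chelated β-diketonate, and ring closure ahead of intermolecular displacement of fluoride by ethoxide, secured by the proximity of the enolate oxygen to C8a and by the MOM group, which keeps the para oxygen from becoming a deactivating phenoxide.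

Step 6
Reactants: 11 6-(methoxymethoxy)-2-[(E)-4-methyl-6-(2,6,6-trimethylcyclohex-1-en-1-yl)hex-3-en-1-yl]-4H-chromen-4-one
Product: 12 (S)-6-(methoxymethoxy)-2-methyl-2-[(E)-4-methyl-6-(2,6,6-trimethylcyclohex-1-en-1-yl)hex-3-en-1-yl]chroman-4-one
Conditions: MeMgBr (1.5 equiv, slow addition), CuBr·SMe2 (5 mol %), chiral ferrocenyl bisphosphine (Josiphos family, 6 mol %), t-BuOMe/CH2Cl2, −78 °C; aq NH4Cl at −78 °C
Reagents that add atoms: methylmagnesium bromide C[Mg]Br
Why: Copper(I)/chiral bisphosphine-catalysed asymmetric conjugate addition of a Grignard reagent to the chromone (a vinylogous ester), a reaction type known for chromones, should deliver methyl to the Re face of C2 under ligand control and create the oxygen-bearing quaternary centre as (S), the cold quench avoiding retro-oxa-Michael opening of the enolate.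

Step 7
Reactants: 12 (S)-6-(methoxymethoxy)-2-methyl-2-[(E)-4-methyl-6-(2,6,6-trimethylcyclohex-1-en-1-yl)hex-3-en-1-yl]chroman-4-one
Product: 13 (2S,4RS)-6-(methoxymethoxy)-2-methyl-2-[(E)-4-methyl-6-(2,6,6-trimethylcyclohex-1-en-1-yl)hex-3-en-1-yl]chroman-4-ol
Conditions: NaBH4, MeOH/THF, 0 °C
Reagents that add atoms: none
Why: Borohydride 1,2-reduction of the aryl ketone should give the benzylic alcohol, whose C4 configuration (epimer mixture) is of no consequence because C4 becomes sp2 in step 8.

Step 8
Reactants: 13 (2S,4RS)-6-(methoxymethoxy)-2-methyl-2-[(E)-4-methyl-6-(2,6,6-trimethylcyclohex-1-en-1-yl)hex-3-en-1-yl]chroman-4-ol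
Product: 15 (S)-6-(methoxymethoxy)-2-methyl-2-[(E)-4-methyl-6-(2,6,6-trimethylcyclohex-1-en-1-yl)hex-3-en-1-yl]-2H-chromene, via C4 sulfamate ester 14 (not isolated)
Conditions: Burgess reagent (1.5 equiv), toluene, rt → 50 °C
Reagents that add atoms: none
Why: Burgess dehydration proceeds by syn (Ei) elimination of the benzylic sulfamate toward the only β-hydrogens (C3–H) and should give the C3=C4 bond under neutral conditions that spare the MOM acetal, the side-chain alkenes and the C2 allylic aryl ether, hence its configuration.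

Step 9
Reactants: 15 (S)-6-(methoxymethoxy)-2-methyl-2-[(E)-4-methyl-6-(2,6,6-trimethylcyclohex-1-en-1-yl)hex-3-en-1-yl]-2H-chromene
Product: 16 (S)-2-methyl-2-[(E)-4-methyl-6-(2,6,6-trimethylcyclohex-1-en-1-yl)hex-3-en-1-yl]-2H-chromen-6-ol (target, CNP0157994.1)
Conditions: HCl (2 M in MeOH, 3 equiv), THF/MeOH, rt
Reagents that add atoms: none
Why: Acid-catalysed acetal exchange with methanol should remove the MOM group as dimethoxymethane at room temperature, well below the temperatures at which 2H-chromenes can racemise by electrocyclic ring opening.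

**Compound list**

1 | dihydro-β-ionone, 4-(2,6,6-trimethylcyclohex-1-en-1-yl)butan-2-one | CC(=O)CCC1=C(C)CCCC1(C)C | starting material
2 | diethyl 4-(2,6,6-trimethylcyclohex-1-en-1-yl)but-1-en-2-yl phosphate | C=C(CCC1=C(C)CCCC1(C)C)OP(=O)(OCC)OCC | intermediate (not isolated)
3 | 2-(but-3-yn-1-yl)-1,3,3-trimethylcyclohex-1-ene | C#CCCC1=C(C)CCCC1(C)C | intermediate
4 | dimethyl[(E)-2-methyl-4-(2,6,6-trimethylcyclohex-1-en-1-yl)but-1-en-1-yl]aluminium | C[Al](C)/C=C(C)/CCC1=C(C)CCCC1(C)C | intermediate (not isolated)
5 | 2-[(E)-4-iodo-3-methylbut-3-en-1-yl]-1,3,3-trimethylcyclohex-1-ene | I/C=C(C)/CCC1=C(C)CCCC1(C)C | intermediate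
6 | (3-ethoxy-3-oxopropyl)zinc bromide | CCOC(=O)CC[Zn]Br | starting material
7 | ethyl (E)-5-methyl-7-(2,6,6-trimethylcyclohex-1-en-1-yl)hept-4-enoate | CCOC(=O)CC/C=C(C)/CCC1=C(C)CCCC1(C)C | intermediate
8 | 1-(2-fluoro-5-hydroxyphenyl)ethan-1-one | CC(=O)c1cc(O)ccc1F | starting material
9 | 1-[2-fluoro-5-(methoxymethoxy)phenyl]ethan-1-one | CC(=O)c1cc(OCOC)ccc1F | intermediate
10 | (E)-1-[2-fluoro-5-(methoxymethoxy)phenyl]-7-methyl-9-(2,6,6-trimethylcyclohex-1-en-1-yl)non-6-ene-1,3-dione | O=C(CC(=O)CC/C=C(C)/CCC1=C(C)CCCC1(C)C)c1cc(OCOC)ccc1F | intermediate (not isolated)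
11 | 6-(methoxymethoxy)-2-[(E)-4-methyl-6-(2,6,6-trimethylcyclohex-1-en-1-yl)hex-3-en-1-yl]-4H-chromen-4-one | O=C1C=C(CC/C=C(C)/CCC2=C(C)CCCC2(C)C)Oc2ccc(OCOC)cc12 | intermediate
12 | (S)-6-(methoxymethoxy)-2-methyl-2-[(E)-4-methyl-6-(2,6,6-trimethylcyclohex-1-en-1-yl)hex-3-en-1-yl]chroman-4-one | CC1=C(CC/C(C)=C/CC[C@@]2(C)CC(=O)c3cc(OCOC)ccc3O2)C(C)(C)CCC1 | intermediate
13 | (2S,4RS)-6-(methoxymethoxy)-2-methyl-2-[(E)-4-methyl-6-(2,6,6-trimethylcyclohex-1-en-1-yl)hex-3-en-1-yl]chroman-4-ol | CC1=C(CC/C(C)=C/CC[C@@]2(C)CC(O)c3cc(OCOC)ccc3O2)C(C)(C)CCC1 | intermediate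
14 | triethylammonium salt of the C4 O-[N-(methoxycarbonyl)sulfamate] of 13 | CC1=C(CC/C(C)=C/CC[C@@]2(C)CC(OS(=O)(=O)[N-]C(=O)OC)c3cc(OCOC)ccc3O2)C(C)(C)CCC1.CC[NH+](CC)CC | intermediate (not isolated)
15 | (S)-6-(methoxymethoxy)-2-methyl-2-[(E)-4-methyl-6-(2,6,6-trimethylcyclohex-1-en-1-yl)hex-3-en-1-yl]-2H-chromene | CC1=C(CC/C(C)=C/CC[C@@]2(C)C=Cc3cc(OCOC)ccc3O2)C(C)(C)CCC1 | intermediate
16 | (S)-2-methyl-2-[(E)-4-methyl-6-(2,6,6-trimethylcyclohex-1-en-1-yl)hex-3-en-1-yl]-2H-chromen-6-ol | CC1=C(CC/C(C)=C/CC[C@@]2(C)C=Cc3cc(O)ccc3O2)C(C)(C)CCC1 | target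

**Step count and risks**

Total steps: 9. Longest linear sequence: 8 (steps 1, 2, 3, 5, 6, 7, 8, 9; step 4 is the side branch).

Steps most likely to fail:

1. Step 6. Facial discrimination at the tetrasubstituted C2 may be insufficient, and γ-deprotonation of the 2-alkyl group, 1,2-addition or ring opening of the enolate (retro-oxa-Michael) may compete or erode the enantiomeric purity. Fallback: setting out from 11, addition of lithium dimethylcuprate with TMSCl (THF, −78 °C, acidic work-up) without chiral ligand would give the racemic chromanone F1. Preparative chromatography on a chiral stationary phase (SFC) would then separate 12 from its enantiomer, the (R)-chromanone F2. The route is rejoined at 12.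

2. Step 5. Under the one-pot conditions the ketone enolate may self-condense, the Claisen condensation may stall, and ethoxide may displace fluoride intermolecularly before the ring closes. Fallback: setting out from 7, saponification (LiOH, THF/H2O) would give (E)-5-methyl-7-(2,6,6-trimethylcyclohex-1-en-1-yl)hept-4-enoic acid F3, and oxalyl chloride with catalytic DMF in CH2Cl2 would convert it into the acid chloride F4. C-Acylation of the preformed lithium enolate of 9 (LiHMDS, 2.2 equiv, THF, −78 °C) with F4 would give diketone 10, now isolated. Separate ring closure with Cs2CO3 in DMSO at 90 °C, with no alkoxide present, returns the route at 11.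

3. Step 1. Enolisation may occur partly toward the methylene side of the ketone, so that the internal enol phosphate leads to allene and internal alkyne contaminants. Fallback: setting out from 1, addition of vinylmagnesium bromide (THF, 0 °C) would give the tertiary allylic alcohol 3-methyl-5-(2,6,6-trimethylcyclohex-1-en-1-yl)pent-1-en-3-ol F5. Johnson–Claisen rearrangement (triethyl orthoacetate, catalytic propionic acid, 140 °C) would then give ester 7 together with its (Z)-isomer F6, to be separated on silver nitrate-impregnated silica. The route is rejoined at 7, bypassing 3 and 5; geometric control in this rearrangement is poor, which is why it serves only as the fallback.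

Further compounds
F1 | step 6 | racemic 6-(methoxymethoxy)-2-methyl-2-[(E)-4-methyl-6-(2,6,6-trimethylcyclohex-1-en-1-yl)hex-3-en-1-yl]chroman-4-one | CC1=C(CC/C(C)=C/CCC2(C)CC(=O)c3cc(OCOC)ccc3O2)C(C)(C)CCC1
F2 | step 6 | (R)-6-(methoxymethoxy)-2-methyl-2-[(E)-4-methyl-6-(2,6,6-trimethylcyclohex-1-en-1-yl)hex-3-en-1-yl]chroman-4-one | CC1=C(CC/C(C)=C/CC[C@]2(C)CC(=O)c3cc(OCOC)ccc3O2)C(C)(C)CCC1
F3 | step 5 | (E)-5-methyl-7-(2,6,6-trimethylcyclohex-1-en-1-yl)hept-4-enoic acid | OC(=O)CC/C=C(C)/CCC1=C(C)CCCC1(C)C
F4 | step 5 | (E)-5-methyl-7-(2,6,6-trimethylcyclohex-1-en-1-yl)hept-4-enoyl chloride | ClC(=O)CC/C=C(C)/CCC1=C(C)CCCC1(C)C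
F5 | step 1 | 3-methyl-5-(2,6,6-trimethylcyclohex-1-en-1-yl)pent-1-en-3-ol (racemic) | C=CC(C)(O)CCC1=C(C)CCCC1(C)C
F6 | step 1 | ethyl (Z)-5-methyl-7-(2,6,6-trimethylcyclohex-1-en-1-yl)hept-4-enoate | CCOC(=O)CC/C=C(C)\CCC1=C(C)CCCC1(C)C
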